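In flavan numbering (ring A benzo, ring C pyran, ring D acylphloroglucinol), ring C (O1–C2–C3–C4–C4a–C8a) is cut at C3–C4 and O1–C8a. The key step exploits that C4 is benzylic to ring A and that C8a lies ortho to C4a and meta to the C7 oxygen: a 2-fluorobenzyl phenyl sulfide carbanion (C4 nucleophile, C8a electrophile) and an enantiopure (R)-aryloxirane (C3 electrophile, O1 nucleophile) merge in a one-pot epoxide opening/SNAr annulation that carries C2 in from the epoxide. The C4 phenylthio group left by the annulation then leaves under silver activation, and the acylphloroglucinol (ring D) adds trans to the C2 aryl group; hydrogenolysis of two benzyl ethers finishes the synthesis.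

Key step: step 3

Assumption: the fluoro aldehyde, thiophenol, the bromo ketone, phloroglucinol and dodecanoyl chloride are taken as commercially available; the target is (2S,4R), that is 2,4-trans.

Step 1
Reactants: 1 4-(benzyloxy)-2-fluorobenzaldehyde; 2 benzenethiol
Product: 3 4-(benzyloxy)-2-fluoro-1-[(phenylsulfanyl)methyl]benzene
Conditions: Et3SiH, CF3CO2H, CH2Cl2, 0 °C to rt
Reagents that add atoms: none
Why: Acid-promoted condensation of the aldehyde with the thiol gives an aryl-stabilised thionium ion that the silane reduces in situ (reductive thioetherification by ionic hydrogenation), and no stereocentre is formed.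

Step 2
Reactants: 4 1-[4-(benzyloxy)phenyl]-2-bromoethan-1-one
Product: 6 (2R)-2-[4-(benzyloxy)phenyl]oxirane, via (R)-bromohydrin 5 (not isolated)
Conditions: (R)-1-methyl-3,3-diphenyltetrahydro-1H,3H-pyrrolo[1,2-c][1,3,2]oxazaborole (10 mol%), BH3·SMe2, THF, 0 °C; MeOH quench; then 2 M NaOH aq, rt
Reagents that add atoms: none
Why: CBS reduction, in which the catalyst–borane complex binds the ketone with the aryl group as the large substituent and delivers hydride to one face to set the (R)-carbinol centre, is followed by an intramolecular Williamson displacement of the primary bromide that does not touch that centre.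

Step 3
Reactants: 3 4-(benzyloxy)-2-fluoro-1-[(phenylsulfanyl)methyl]benzene; 6 (2R)-2-[4-(benzyloxy)phenyl]oxirane
Product: 9 (2S)-7-(benzyloxy)-2-[4-(benzyloxy)phenyl]-4-(phenylsulfanyl)-3,4-dihydro-2H-1-benzopyran (C4 epimers), via lithiated sulfide 7 (not isolated), via lithium alkoxide 8 (not isolated)
Conditions: LiN(iPr)2 (1.05 equiv), THF, −78 to −40 °C; 6, −78 to 0 °C; then KOtBu (1 equiv), DMPU, 70 °C
Reagents that add atoms: none
Why: Lithiation of 3 alpha to sulfur gives the sulfur- and aryl-stabilised carbanion 7, which opens epoxide 6 by SN2 attack at its unsubstituted CH2 terminus (C3–C4 formed) and releases alkoxide 8; once potassium and DMPU loosen the ion pair, this alkoxide displaces fluoride at C8a by addition–elimination (SNAr) through a Meisenheimer adduct (O1–C8a formed). The closest known reaction types are the alkylation of alpha-thio benzylic and 2-aryl-1,3-dithiane carbanions with terminal epoxides and the base-mediated cyclisation of 3-(2-fluorophenyl)propan-1-olates to chromans, here run in one flask as a formal [3+3] annulation. Ring C closes in a 6-exo-trig mode at the ipso carbon C8a (the C8a–C8 π bond that takes up the charge lies outside the new ring), helped by the inductive pull of the C7 benzyloxy group meta to fluorine; should base instead trigger elimination to the C8–C8a aryne, the same C7 group directs the tethered alkoxide to C8a, so both pathways should converge on 9. C2 is not a reacting centre: the configuration of the (R)-epoxide is carried over unchanged and is named (2S) in 9 only because the substituent priorities change, while C4 forms without control as an epimer mixture that is harmless because C4 is planarised in step 5. The step needs terminal instead of benzylic epoxide opening, which the soft, hindered carbanion under Lewis-acid-free conditions should secure, and it needs the alkoxide, not a C4 carbanion, to be the resting anion during ring closure, which the choice of a sulfide (C4–H less acidic than the alcohol) in place of a sulfone secures.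

Step 4
Reactants: 10 benzene-1,3,5-triol (phloroglucinol); 11 dodecanoyl chloride
Product: 12 1-(2,4,6-trihydroxyphenyl)dodecan-1-one
Conditions: AlCl3 (3 equiv), PhNO2–CH2Cl2, 0 to 60 °C; aq HCl work-up
Reagents that add atoms: none
Why: Friedel–Crafts acylation of the threefold activated ring should stop at monoacylation because the chelated aryl ketone is deactivated, and no stereocentre is formed.

Step 5
Reactants: 9 (2S)-7-(benzyloxy)-2-[4-(benzyloxy)phenyl]-4-(phenylsulfanyl)-3,4-dihydro-2H-1-benzopyran; 12 1-(2,4,6-trihydroxyphenyl)dodecan-1-one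
Product: 14 1-{3-[(2S,4R)-7-(benzyloxy)-2-[4-(benzyloxy)phenyl]-3,4-dihydro-2H-1-benzopyran-4-yl]-2,4,6-trihydroxyphenyl}dodecan-1-one, via flavan-4-yl cation 13 (not isolated)
Conditions: AgBF4 (1.5 equiv), 12 in excess (3 equiv), THF, −20 to 0 °C
Reagents that add atoms: none
Why: The thiophilic silver cation of AgBF4 abstracts the phenylthio group to give the C4 benzylic cation 13 (stabilised by O1 and the C7 benzyloxy group), which undergoes Friedel–Crafts alkylation by one of the two equivalent free positions of ring D (excess 12 suppresses double alkylation), the nucleophile entering pseudo-axially on the half-chair anti to the pseudo-equatorial C2 aryl group, so that C4 should be set 2,4-trans, that is (4R), under substrate control from C2.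

Step 6
Reactants: 14 1-{3-[(2S,4R)-7-(benzyloxy)-2-[4-(benzyloxy)phenyl]-3,4-dihydro-2H-1-benzopyran-4-yl]-2,4,6-trihydroxyphenyl}dodecan-1-one
Product: 15 (+)-myristinin A
Conditions: H2 (1 atm), 10% Pd/C, EtOAc–MeOH, rt
Reagents that add atoms: none
Why: Catalytic hydrogenolysis cleaves the two aryl benzyl ethers under neutral conditions that should leave the hydrogen-bonded aryl ketone and both stereocentres of ring C untouched.

Compound list
1 | 4-(benzyloxy)-2-fluorobenzaldehyde | O=Cc1ccc(OCc2ccccc2)cc1F | starting material
2 | benzenethiol (thiophenol) | Sc1ccccc1 | starting material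
3 | 4-(benzyloxy)-2-fluoro-1-[(phenylsulfanyl)methyl]benzene | Fc1cc(OCc2ccccc2)ccc1CSc1ccccc1 | intermediate
4 | 1-[4-(benzyloxy)phenyl]-2-bromoethan-1-one | O=C(CBr)c1ccc(OCc2ccccc2)cc1 | starting material
5 | (1R)-1-[4-(benzyloxy)phenyl]-2-bromoethan-1-ol (formed in the flask) | O[C@@H](CBr)c1ccc(OCc2ccccc2)cc1 | intermediate
6 | (2R)-2-[4-(benzyloxy)phenyl]oxirane | c1ccccc1COc1ccc(cc1)[C@@H]1CO1 | intermediate
7 | [4-(benzyloxy)-2-fluorophenyl](phenylsulfanyl)methyllithium (formed in the flask) | [Li]C(Sc1ccccc1)c1ccc(OCc2ccccc2)cc1F | intermediate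
8 | lithium (1S)-1-[4-(benzyloxy)phenyl]-3-[4-(benzyloxy)-2-fluorophenyl]-3-(phenylsulfanyl)propan-1-olate (C3 epimers; formed in the flask) | [Li+].[O-][C@@H](CC(Sc1ccccc1)c1ccc(OCc2ccccc2)cc1F)c1ccc(OCc2ccccc2)cc1 | intermediate
9 | (2S)-7-(benzyloxy)-2-[4-(benzyloxy)phenyl]-4-(phenylsulfanyl)-3,4-dihydro-2H-1-benzopyran (C4 epimers) | c1ccccc1SC1C[C@@H](c2ccc(OCc3ccccc3)cc2)Oc2cc(OCc3ccccc3)ccc12 | intermediate
10 | benzene-1,3,5-triol (phloroglucinol) | Oc1cc(O)cc(O)c1 | starting material
11 | dodecanoyl chloride | CCCCCCCCCCCC(=O)Cl | starting material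
12 | 1-(2,4,6-trihydroxyphenyl)dodecan-1-one | CCCCCCCCCCCC(=O)c1c(O)cc(O)cc1O | intermediate
13 | (2S)-7-(benzyloxy)-2-[4-(benzyloxy)phenyl]-3,4-dihydro-2H-1-benzopyran-4-ylium tetrafluoroborate (formed in the flask) | [CH+]1C[C@@H](c2ccc(OCc3ccccc3)cc2)Oc2cc(OCc3ccccc3)ccc21.F[B-](F)(F)F | intermediate
14 | 1-{3-[(2S,4R)-7-(benzyloxy)-2-[4-(benzyloxy)phenyl]-3,4-dihydro-2H-1-benzopyran-4-yl]-2,4,6-trihydroxyphenyl}dodecan-1-one | CCCCCCCCCCCC(=O)c1c(O)cc(O)c([C@@H]2C[C@@H](c3ccc(OCc4ccccc4)cc3)Oc3cc(OCc4ccccc4)ccc32)c1O | intermediate
15 | (+)-myristinin A, 1-{2,4,6-trihydroxy-3-[(2S,4R)-7-hydroxy-2-(4-hydroxyphenyl)-3,4-dihydro-2H-1-benzopyran-4-yl]phenyl}dodecan-1-one | CCCCCCCCCCCC(=O)c1c(O)cc(O)c([C@@H]2C[C@@H](c3ccc(O)cc3)Oc3cc(O)ccc32)c1O | target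

Total step count: 6. Longest linear sequence: 4 steps (steps 1, 3, 5 and 6; the branch through step 2 is equally long).

Steps most likely to fail

Step 3. The ring closure is a substitution on a fluoroarene that carries no strong acceptor, so the cascade may stall at the open-chain alkoxide or be overtaken by intermolecular attack of tert-butoxide; benzylic opening of the electron-rich epoxide is a second, smaller risk. The fallback separates the two bond formations and closes the ring by copper catalysis on a bromide. It sets out from 2 and 6 and comes back at 9. Commercial 4-(benzyloxy)-2-bromobenzaldehyde F1 is coupled with 2 under the conditions of step 1 to give 4-(benzyloxy)-2-bromo-1-[(phenylsulfanyl)methyl]benzene F2. Its lithio derivative (LiN(iPr)2, THF, −78 °C) opens 6 and, after aqueous work-up, should give (1S)-1-[4-(benzyloxy)phenyl]-3-[4-(benzyloxy)-2-bromophenyl]-3-(phenylsulfanyl)propan-1-ol F3. An Ullmann-type intramolecular etherification (CuI, 1,10-phenanthroline, Cs2CO3, toluene, 110 °C) then closes O1–C8a to give 9.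

Step 5. Irreversible silver-promoted ionisation may give poor facial selectivity at C4, and the cation may also be consumed by double alkylation of ring D or by ring A of a second molecule. The fallback changes the electrophile to the alcohol and the activation to reversible Brønsted acid catalysis. It sets out from 9 and comes back at 14. S-Methylation of 9 (MeOTf, CH2Cl2, 0 °C) gives [(2S)-7-(benzyloxy)-2-[4-(benzyloxy)phenyl]-3,4-dihydro-2H-1-benzopyran-4-yl](methyl)phenylsulfonium trifluoromethanesulfonate F4. Hydrolysis in the same flask (aq NaHCO3, THF) should give (2S)-7-(benzyloxy)-2-[4-(benzyloxy)phenyl]-3,4-dihydro-2H-1-benzopyran-4-ol F5 as an epimer mixture. Dehydrative Friedel–Crafts alkylation of excess 12 with F5 (TsOH·H2O cat., dioxane, rt) then gives 14; because ionisation at C4 is reversible under these conditions, the mixture should drain toward the 2,4-trans isomer.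

Step 6. Traces of sulfur or silver carried over from step 5 may poison the catalyst, and forcing the reaction risks hydrogenolysis of the benzylic C2–O1 bond of ring C. The fallback replaces reductive cleavage by Lewis-acid dealkylation with a cation scavenger: BCl3 and pentamethylbenzene in CH2Cl2 at −78 °C. It sets out from 14 and comes back at 15 without a new intermediate.

Further compounds
F1 | step 3 | 4-(benzyloxy)-2-bromobenzaldehyde | O=Cc1ccc(OCc2ccccc2)cc1Br
F2 | step 3 | 4-(benzyloxy)-2-bromo-1-[(phenylsulfanyl)methyl]benzene | Brc1cc(OCc2ccccc2)ccc1CSc1ccccc1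
F3 | step 3 | (1S)-1-[4-(benzyloxy)phenyl]-3-[4-(benzyloxy)-2-bromophenyl]-3-(phenylsulfanyl)propan-1-ol (C3 epimers) | O[C@@H](CC(Sc1ccccc1)c1ccc(OCc2ccccc2)cc1Br)c1ccc(OCc2ccccc2)cc1
F4 | step 5 | [(2S)-7-(benzyloxy)-2-[4-(benzyloxy)phenyl]-3,4-dihydro-2H-1-benzopyran-4-yl](methyl)phenylsulfonium trifluoromethanesulfonate | C[S+](c1ccccc1)C1C[C@@H](c2ccc(OCc3ccccc3)cc2)Oc2cc(OCc3ccccc3)ccc12.[O-]S(=O)(=O)C(F)(F)F
F5 | step 5 | (2S)-7-(benzyloxy)-2-[4-(benzyloxy)phenyl]-3,4-dihydro-2H-1-benzopyran-4-ol (C4 epimers) | OC1C[C@@H](c2ccc(OCc3ccccc3)cc2)Oc2cc(OCc3ccccc3)ccc12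
F0 | step 6 | none | none
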